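**Plan**

1. Drimane numbering: ring A = C1–C5 and C10 (C3 ketone, C4 gem-dimethyl); ring B = C5–C10 (C7=C8, methyl on C8); C11 = the OCH2 carbon on C9.
2. Retrosynthetic cuts, in order: the C11–O(aryl) ether; C3=O and C1–C2 back to an allylic silyl ether; the C9–C10 bond of ring B by an oxy-Cope transform (re-forming a C2–C7 bond, which gives a bicyclo[2.2.2]octenol); the C7–C8 bond (ketone + alkenyllithium); the C2–C3 and C4–C5 bonds (Diels–Alder).
3. Enabling feature: ring B is cis-fused to ring A and holds an enol-type C7=C8 olefin next to the vicinal stereocentres C9 and quaternary C10. This is the product pattern of a [3,3] shift in a 2-alkenylbicyclo[2.2.2]oct-5-en-2-ol.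
4. Forward order: ring A is made first, locked in a bicyclo[2.2.2]octenone (creosol-derived dienone + silyl enol ether of isobutyraldehyde); the C8–C9–C11 unit is added as an alkenyllithium; ring B closes in the sigmatropic step; two reductions, etherification with umbelliferone and C3 oxidation finish the synthesis.
5. Stereochemistry: absolute configuration from a sulfoximine resolution of the bicyclic ketone; cis C5/C10 from the cage; C9 from the (E) geometry of the alkenyl group in the enforced boat; the C3 carbinol centre is temporary.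

Key step: step 9

Remark: the silyl enol ether is assumed to add endo in step 2; the carbinol centre this creates is oxidised in the last step, so its configuration is of no consequence for the target.
Remark: which of the two sulfoximine adducts carries the (1R,4S,7S) cage would be settled by X-ray analysis, with the sulfur centre of known configuration as internal reference.
Remark: in the decalins, "cis to CH3-10" means on the face of the C10 methyl group; CIP descriptors are given in drimane numbering.

**Route**

Step 1
Reactants: 1 isobutyraldehyde (2-methylpropanal)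
Product: 2 tert-butyldimethyl[(2-methylprop-1-en-1-yl)oxy]silane
Conditions: TBSOTf, Et3N, CH2Cl2, 0 °C to rt
Reagents that add atoms: tert-butyldimethylsilyl triflate, CC(C)(C)[Si](C)(C)OS(=O)(=O)C(F)(F)F
Why: O-silylation of the amine-generated enolate of an aldehyde with a single α-hydrogen is a standard silyl enol ether synthesis, and no E/Z question arises because the β-carbon carries two methyl groups.

Step 2
Reactants: 3 creosol (2-methoxy-4-methylphenol); 2 tert-butyldimethyl[(2-methylprop-1-en-1-yl)oxy]silane
Product: 5 rac-(1R*,4S*,7S*)-7-[(tert-butyldimethylsilyl)oxy]-3,3-dimethoxy-5,8,8-trimethylbicyclo[2.2.2]oct-5-en-2-one, via masked o-benzoquinone 4 (not isolated)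
Conditions: PhI(OAc)2, MeOH, 2 (5 equiv), 0 °C to 40 °C, slow addition of 3
Reagents that add atoms: methanol, CO
Why: Hypervalent-iodine oxidation of the 2-methoxyphenol in methanol gives the 6,6-dimethoxycyclohexa-2,4-dienone 4, an electron-poor diene that the excess enol ether should trap in an inverse-electron-demand Diels–Alder reaction before it dimerises; the nucleophilic dimethyl-bearing carbon bonds to the dienone terminus remote from the carbonyl and the oxygenated carbon to the terminus next to it, endo approach places the silyloxy group syn to the new olefin, and the adduct is racemic.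

Step 3
Reactants: 5 rac-(1R*,4S*,7S*)-7-[(tert-butyldimethylsilyl)oxy]-3,3-dimethoxy-5,8,8-trimethylbicyclo[2.2.2]oct-5-en-2-one
Product: 7 rac-(1R*,4S*,7S*)-7-[(tert-butyldimethylsilyl)oxy]-5,8,8-trimethylbicyclo[2.2.2]oct-5-en-2-one, via monomethoxy ketone 6 (not isolated)
Conditions: SmI2 (6 equiv), THF–MeOH, 0 °C to rt
Reagents that add atoms: none
Why: Electron transfer from SmI2 to the ketone gives a ketyl that expels the adjacent methoxide, and a second electron plus protonation by methanol returns the ketone, twice in succession; this reductive removal of α-alkoxy groups is established for adducts of masked o-benzoquinones and touches no stereocentre of the cage.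

Step 4
Reactants: 7 rac-(1R*,4S*,7S*)-7-[(tert-butyldimethylsilyl)oxy]-5,8,8-trimethylbicyclo[2.2.2]oct-5-en-2-one
Product: 8 (1R,2R,4S,7S)-7-[(tert-butyldimethylsilyl)oxy]-5,8,8-trimethyl-2-{[(S)-N-methyl-S-phenylsulfonimidoyl]methyl}bicyclo[2.2.2]oct-5-en-2-ol
Conditions: (S)-N,S-dimethyl-S-phenylsulfoximine, n-BuLi, THF, −78 °C; then 7, −78 °C; separation of the two adducts on silica gel
Reagents that add atoms: (S)-N,S-dimethyl-S-phenylsulfoximine, C[S@@](=O)(=NC)c1ccccc1
Why: Addition of the lithiated enantiopure sulfoximine to the racemic ketone (classical sulfoximine resolution of ketones) should occur from the open olefin face of each enantiomer and give two diastereomeric β-hydroxy sulfoximines that differ only in the sense of the cage and are separable by chromatography or crystallisation.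

Step 5
Reactants: 8 (1R,2R,4S,7S)-7-[(tert-butyldimethylsilyl)oxy]-5,8,8-trimethyl-2-{[(S)-N-methyl-S-phenylsulfonimidoyl]methyl}bicyclo[2.2.2]oct-5-en-2-ol
Product: 9 (1R,4S,7S)-7-[(tert-butyldimethylsilyl)oxy]-5,8,8-trimethylbicyclo[2.2.2]oct-5-en-2-one
Conditions: toluene, 110 °C
Reagents that add atoms: none
Why: β-Hydroxy sulfoximines revert on heating to ketone and sulfoximine (thermal retro-addition), which should release the ketone as a single enantiomer without touching its three stereocentres.

Step 6
Reactants: 10 but-2-yn-1-ol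
Product: 11 tert-butyl(but-2-yn-1-yloxy)dimethylsilane
Conditions: TBSCl, imidazole, CH2Cl2, rt
Reagents that add atoms: tert-butyldimethylsilyl chloride, CC(C)(C)[Si](C)(C)Cl
Why: Silylation of a primary alcohol under imidazole catalysis is routine, and the bulky silyl ether later steers the hydrozirconation.

Step 7
Reactants: 11 tert-butyl(but-2-yn-1-yloxy)dimethylsilane
Product: 13 (E)-tert-butyl[(3-iodobut-2-en-1-yl)oxy]dimethylsilane, via alkenylzirconocene chloride 12 (not isolated)
Conditions: Cp2Zr(H)Cl (2 equiv), THF, 50 °C; then I2, 0 °C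
Reagents that add atoms: iodine, II
Why: syn-Hydrozirconation of the internal alkyne followed by equilibration with excess Cp2Zr(H)Cl should place zirconium on the methyl-bearing carbon, away from the silyloxymethyl group, and iodinolysis with retention then gives the (E)-iodide with CH3 and CH2OTBS cis.

Step 8
Reactants: 13 (E)-tert-butyl[(3-iodobut-2-en-1-yl)oxy]dimethylsilane; 9 (1R,4S,7S)-7-[(tert-butyldimethylsilyl)oxy]-5,8,8-trimethylbicyclo[2.2.2]oct-5-en-2-one
Product: 15 (1R,2R,4S,7S)-7-[(tert-butyldimethylsilyl)oxy]-2-{(2E)-4-[(tert-butyldimethylsilyl)oxy]but-2-en-2-yl}-5,8,8-trimethylbicyclo[2.2.2]oct-5-en-2-ol, via alkenyllithium 14 (not isolated)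
Conditions: 13, t-BuLi (2 equiv), Et2O, −78 °C; then 9, −78 to −40 °C
Reagents that add atoms: none
Why: Iodine–lithium exchange retains the olefin geometry, and 1,2-addition to a bicyclo[2.2.2]oct-5-en-2-one normally occurs from the face syn to the C5=C6 olefin, here the face away from the ethano bridge that carries the gem-dimethyl and silyloxy groups, so the new carbinol centre (2R) should carry the alkenyl group syn to the olefin.

Step 9
Reactants: 15 (1R,2R,4S,7S)-7-[(tert-butyldimethylsilyl)oxy]-2-{(2E)-4-[(tert-butyldimethylsilyl)oxy]but-2-en-2-yl}-5,8,8-trimethylbicyclo[2.2.2]oct-5-en-2-ol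
Product: 18 cis-decalin enol triflate (drimane numbering: 7-OTf on C7=C8; C1=C2; 3-OTBS; 11-OTBS; 3S,5S,9S,10S), via potassium alkoxide 16 (not isolated), via potassium enolate 17 (not isolated)
Conditions: KN(SiMe3)2, 18-crown-6, THF, 0 °C to rt; then PhNTf2, −78 °C to rt
Reagents that add atoms: N-phenylbis(trifluoromethanesulfonimide), O=S(=O)(N(c1ccccc1)S(=O)(=O)C(F)(F)F)C(F)(F)F
Why: KN(SiMe3)2 with 18-crown-6 converts 15 into the loosely ion-paired alkoxide 16, whose charge weakens the bond between the carbinol carbon and the neighbouring bridgehead (C7–C2) and accelerates a [3,3] sigmatropic shift in which the alkenyl terminus C9 bonds to the methyl-bearing carbon of the cage olefin (C10); the resulting enolate 17 has its double bond fixed at C7=C8 and is sulfonylated on oxygen by PhNTf2. The closest known reaction type is the anionic oxy-Cope rearrangement of 2-alkenylbicyclo[2.2.2]oct-5-en-2-ols to cis-decalin enolates that are trapped by electrophiles. Ring B (C5–C10) closes in a six-centre pericyclic mode through the single new C9–C10 bond, suprafacially on both allyl units, via the boat array that the cage enforces. C10 is controlled by the cage, because C9 can reach it only from the face on which the C6–C7 bridge is already attached, so H-5 and CH3-10 must come out cis; C9 is controlled by the (E) geometry of the alkenyl group, which turns CH2OTBS outward in the boat and so places C11 trans to CH3-10. The step needs the alkenyl group syn to the cage olefin (secured by the facial selectivity of step 8) and [3,3] over [1,3] shift or fragmentation (secured by the rigid alignment and the strain released on opening the cage); the endo silyloxy group points away from the alkoxide and the (E) olefin holds the other silyl ether remote, so no silyl transfer is expected.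

Step 10
Reactants: 18 cis-decalin enol triflate (7-OTf; C1=C2; 3,11-bis-OTBS)
Product: 19 cis-decalin enol triflate with saturated C1–C2 (7-OTf on C7=C8; 3-OTBS; 11-OTBS; 3S,5S,9S,10S)
Conditions: RhCl(PPh3)3 (10 mol %), H2 (4 atm), toluene–EtOH, 40 °C
Reagents that add atoms: none
Why: Homogeneous hydrogenation with RhCl(PPh3)3 reduces cis-disubstituted olefins but not tetrasubstituted ones, so only C1=C2 should be saturated while the enol triflate and silyl ethers remain, and no stereocentre is formed or disturbed.

Step 11
Reactants: 19 cis-decalin enol triflate with saturated C1–C2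
Product: 20 (3S,5S,9R,10S)-3,11-bis[(tert-butyldimethylsilyl)oxy] cis-decalin with C7=C8 olefin (C7–H)
Conditions: Pd(OAc)2, PPh3, HCO2H, n-Bu3N, DMF, 60 °C
Reagents that add atoms: none
Why: Zerovalent palladium inserts into the C7–O triflate bond, formate delivers hydride with loss of CO2 and reductive elimination gives the C7–H olefin (palladium-catalysed formate reduction of enol triflates), which fixes the double bond at C7=C8 without affecting C9.

Step 12
Reactants: 20 bis-silyl ether with C7=C8 olefin
Product: 21 (3S,5S,9R,10S)-3,11-diol of the cis-decalin with C7=C8 olefin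
Conditions: Bu4NF (4 equiv), THF, 60 °C
Reagents that add atoms: none
Why: Fluoride cleaves both Si–O bonds (desilylation), warming being needed for the ether at C3 next to the quaternary C4, and no stereocentre is involved.

Step 13
Reactants: 21 (3S,5S,9R,10S)-3,11-diol; 22 umbelliferone (7-hydroxy-2H-chromen-2-one)
Product: 23 (3S,5S,9R,10S)-11-(2-oxo-2H-chromen-7-yloxy) cis-decalin-3-ol with C7=C8 olefin
Conditions: PPh3, DIAD, THF, 0 °C to rt
Reagents that add atoms: none
Why: In this Mitsunobu etherification the acidic phenol protonates the betaine and its phenoxide displaces the oxyphosphonium group at the primary, non-stereogenic C11, while the C3 carbinol flanked by the quaternary C4 is too hindered to react.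

Step 14
Reactants: 23 (3S,5S,9R,10S)-11-(2-oxo-2H-chromen-7-yloxy) cis-decalin-3-ol
Product: 24 7-{[(1R,4aS,8aS)-2,5,5,8a-tetramethyl-6-oxo-1,4,4a,5,6,7,8,8a-octahydronaphthalen-1-yl]methoxy}-2H-chromen-2-one (target; 5S,9R,10S in drimane numbering)
Conditions: Dess–Martin periodinane, CH2Cl2, rt
Reagents that add atoms: none
Why: Dess–Martin oxidation converts the secondary alcohol into the C3 ketone under neutral conditions that leave the trisubstituted olefin, the aryl ether and the coumarin lactone intact, and the ketone has no α-stereocentre that could epimerise.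

**Compound list**

1 | isobutyraldehyde (2-methylpropanal) | CC(C)C=O | starting material
2 | tert-butyldimethyl[(2-methylprop-1-en-1-yl)oxy]silane | CC(C)=CO[Si](C)(C)C(C)(C)C | intermediate
3 | creosol (2-methoxy-4-methylphenol) | COc1cc(C)ccc1O | starting material
4 | 6,6-dimethoxy-4-methylcyclohexa-2,4-dien-1-one (masked o-benzoquinone, not isolated) | COC1(OC)C=C(C)C=CC1=O | intermediate
5 | rac-(1R*,4S*,7S*)-7-[(tert-butyldimethylsilyl)oxy]-3,3-dimethoxy-5,8,8-trimethylbicyclo[2.2.2]oct-5-en-2-one (silyloxy group syn to C5=C6; one enantiomer drawn) | O=C1[C@@H]2C=C(C)[C@H](C1(OC)OC)C(C)(C)[C@H]2O[Si](C)(C)C(C)(C)C | intermediate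
6 | rac-7-[(tert-butyldimethylsilyl)oxy]-3-methoxy-5,8,8-trimethylbicyclo[2.2.2]oct-5-en-2-one (cage as in 5, both epimers at C3, not isolated) | O=C1[C@@H]2C=C(C)[C@H](C1OC)C(C)(C)[C@H]2O[Si](C)(C)C(C)(C)C | intermediate
7 | rac-(1R*,4S*,7S*)-7-[(tert-butyldimethylsilyl)oxy]-5,8,8-trimethylbicyclo[2.2.2]oct-5-en-2-one (one enantiomer drawn) | O=C1[C@@H]2C=C(C)[C@H](C1)C(C)(C)[C@H]2O[Si](C)(C)C(C)(C)C | intermediate
8 | (1R,2R,4S,7S)-7-[(tert-butyldimethylsilyl)oxy]-5,8,8-trimethyl-2-{[(S)-N-methyl-S-phenylsulfonimidoyl]methyl}bicyclo[2.2.2]oct-5-en-2-ol (sulfonimidoylmethyl group syn to C5=C6) | O[C@@]1(C[S@@](=O)(=NC)c2ccccc2)[C@@H]2C=C(C)[C@H](C1)C(C)(C)[C@H]2O[Si](C)(C)C(C)(C)C | intermediate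
9 | (1R,4S,7S)-7-[(tert-butyldimethylsilyl)oxy]-5,8,8-trimethylbicyclo[2.2.2]oct-5-en-2-one | O=C1[C@@H]2C=C(C)[C@H](C1)C(C)(C)[C@H]2O[Si](C)(C)C(C)(C)C | intermediate
10 | but-2-yn-1-ol | CC#CCO | starting material
11 | tert-butyl(but-2-yn-1-yloxy)dimethylsilane | CC#CCO[Si](C)(C)C(C)(C)C | intermediate
12 | chlorobis(cyclopentadienyl){4-[(tert-butyldimethylsilyl)oxy]but-2-en-2-yl}zirconium (Zr and H cis, CH3 and CH2OTBS cis, not isolated) | C/C(=C\CO[Si](C)(C)C(C)(C)C)[Zr](Cl)(C1C=CC=C1)C1C=CC=C1 | intermediate
13 | (E)-tert-butyl[(3-iodobut-2-en-1-yl)oxy]dimethylsilane | C/C(I)=C\CO[Si](C)(C)C(C)(C)C | intermediate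
14 | alkenyllithium from 13 (lithium in place of iodine, geometry retained: CH3 and CH2OTBS cis, not isolated) | [Li]/C(C)=C/CO[Si](C)(C)C(C)(C)C | intermediate
15 | (1R,2R,4S,7S)-7-[(tert-butyldimethylsilyl)oxy]-2-{(2E)-4-[(tert-butyldimethylsilyl)oxy]but-2-en-2-yl}-5,8,8-trimethylbicyclo[2.2.2]oct-5-en-2-ol (alkenyl group syn to C5=C6; precursor of the key step) | O[C@@]1(/C(C)=C/CO[Si](C)(C)C(C)(C)C)[C@@H]2C=C(C)[C@H](C1)C(C)(C)[C@H]2O[Si](C)(C)C(C)(C)C | intermediate
16 | potassium alkoxide of 15 (not isolated) | [K+].[O-][C@@]1(/C(C)=C/CO[Si](C)(C)C(C)(C)C)[C@@H]2C=C(C)[C@H](C1)C(C)(C)[C@H]2O[Si](C)(C)C(C)(C)C | intermediate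
17 | potassium C7 enolate of the cis-decalin (C7=C8 enolate, C1=C2, 3-OTBS, 11-OTBS; not isolated) | [K+].CC1=C([O-])C[C@@H]2C(C)(C)[C@@H](O[Si](C)(C)C(C)(C)C)C=C[C@]2(C)[C@@H]1CO[Si](C)(C)C(C)(C)C | intermediate
18 | (3S,5S,9S,10S) cis-decalin enol triflate: 7-OTf on C7=C8, C1=C2, 3-OTBS, 11-OTBS; H-5, H-9 and O-3 cis to CH3-10, C11 trans (the C9 descriptor differs from the target only through CIP priorities); product of the key step | CC1=C(OS(=O)(=O)C(F)(F)F)C[C@@H]2C(C)(C)[C@@H](O[Si](C)(C)C(C)(C)C)C=C[C@]2(C)[C@@H]1CO[Si](C)(C)C(C)(C)C | intermediate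
19 | (3S,5S,9S,10S) cis-decalin enol triflate with saturated C1–C2: 7-OTf on C7=C8, 3-OTBS, 11-OTBS | CC1=C(OS(=O)(=O)C(F)(F)F)C[C@@H]2C(C)(C)[C@@H](O[Si](C)(C)C(C)(C)C)CC[C@]2(C)[C@@H]1CO[Si](C)(C)C(C)(C)C | intermediate
20 | (3S,5S,9R,10S)-3,11-bis[(tert-butyldimethylsilyl)oxy] cis-decalin with C7=C8 olefin (4,4,8,10-tetramethyl; H-5, H-9 and O-3 cis to CH3-10) | CC1=CC[C@@H]2C(C)(C)[C@@H](O[Si](C)(C)C(C)(C)C)CC[C@]2(C)[C@@H]1CO[Si](C)(C)C(C)(C)C | intermediate
21 | (2S,4aS,5R,8aS)-5-(hydroxymethyl)-1,1,4a,6-tetramethyl-1,2,3,4,4a,5,8,8a-octahydronaphthalen-2-ol (3S,5S,9R,10S in drimane numbering) | CC1=CC[C@@H]2C(C)(C)[C@@H](O)CC[C@]2(C)[C@@H]1CO | intermediate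
22 | umbelliferone (7-hydroxy-2H-chromen-2-one) | O=c1ccc2ccc(O)cc2o1 | starting material
23 | 7-{[(1R,4aS,6S,8aS)-6-hydroxy-2,5,5,8a-tetramethyl-1,4,4a,5,6,7,8,8a-octahydronaphthalen-1-yl]methoxy}-2H-chromen-2-one | CC1=CC[C@@H]2C(C)(C)[C@@H](O)CC[C@]2(C)[C@@H]1COc1ccc2ccc(=O)oc2c1 | intermediate
24 | 7-{[(1R,4aS,8aS)-2,5,5,8a-tetramethyl-6-oxo-1,4,4a,5,6,7,8,8a-octahydronaphthalen-1-yl]methoxy}-2H-chromen-2-one (CNP0262399.3) | CC1=CC[C@@H]2C(C)(C)C(=O)CC[C@]2(C)[C@@H]1COc1ccc2ccc(=O)oc2c1 | target

**Step count and risks**

Total steps: 14. Longest linear sequence: 12 steps (steps 1–5 and 8–14, from isobutyraldehyde); the iodide branch (steps 6 and 7) joins at step 8.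

Steps most likely to fail:

Step 2. The dienone may dimerise, or the silyl enol ether may be lost to methanolysis by the acetic acid released or to the oxidant, before the crowded cycloaddition (bond formation at a fully substituted carbon) takes place. The fallback sets out from 3 and comes back to the route at 5. Creosol would be oxidised with PhI(OAc)2 in MeOH without a trap and the dienone allowed to dimerise to the endo Diels–Alder dimer F1, which is isolated. Heating the dimer F1 with an excess of 2 in mesitylene at 220 °C in a sealed tube should release the dienone by cycloreversion in an aprotic medium free of acid and oxidant, where it is captured by 2 to give 5.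

Step 9. O-Sulfonylation of the crowded tetrasubstituted enolate may be slow, so that proton transfer or decomposition competes and the one-pot sequence gives little triflate. The fallback sets out from 15 and comes back at 18. The rearrangement would be run alone (KN(SiMe3)2, 18-crown-6, THF, rt to 50 °C) and quenched with water to give the cis-fused C7 ketone F2 as a mixture of C8 epimers. The ketone F2 would then be converted into 18 with Tf2O and 2,6-di-tert-butyl-4-methylpyridine in CH2Cl2, conditions that favour the more substituted enol triflate; both epimers converge.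

Step 13. Displacement at the β-branched C11 oxyphosphonium ion may be slow, so that elimination towards C9 or consumption of the betaine takes over. The fallback sets out from 21 and comes back at 23 without any new intermediate. The primary alcohol of 21 would be coupled with commercial 7-bromocoumarin by palladium-catalysed C–O cross-coupling ([Pd(allyl)Cl]2, RockPhos, Cs2CO3, toluene, 90 °C). Here the alcohol oxygen is the nucleophile towards an arylpalladium species, no substitution at C11 is needed, and the hindered C3 carbinol should not compete.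

Further compounds
F1 | step 2 | rac-3,3,10,10-tetramethoxy-7,12-dimethyltricyclo[6.2.2.0^{2,7}]dodeca-5,11-diene-4,9-dione (endo dimer of dienone 4; relative configuration as expected for endo dimerisation, one enantiomer drawn) | O=C1[C@@H]2C=C(C)[C@H](C1(OC)OC)[C@H]3C(OC)(OC)C(=O)C=C[C@@]23C
F2 | step 9 | cis-fused C7 ketone (drimane numbering: 7-oxo, C1=C2, 3-OTBS, 11-OTBS; C8 epimers; other centres as in 18) | CC1C(=O)C[C@@H]2C(C)(C)[C@@H](O[Si](C)(C)C(C)(C)C)C=C[C@]2(C)[C@@H]1CO[Si](C)(C)C(C)(C)C
F0 | step 13 | none | none
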